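(All runs are calculated on assumed constants, noise included.)

Of the constants of this reaction, I tried to read one from two short runs: how much faster the left-handed substrate turns into product than the right-handed one. The flask is the alpha run carried on to the asked time, and the zeta run differs from it in its solid reagent.

| flask | left-handed substrate | right-handed substrate | solid reagent | free catalyst | racemization catalyst | impurity | remark | time |
|---|---|---|---|---|---|---|---|---|
| alpha | 10 mM | 10 mM | 25 mM | 0.93 mM | 0.54 mM | 0.15 mM | the very flask that is asked about, followed so far |  |
| zeta | 10 mM | 10 mM | 12 mM | 0.93 mM | 0.54 mM | 0.15 mM | run made earlier |  |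
| flask | 10 mM | 10 mM | 25.0 mM | 0.93 mM | 0.54 mM | 0.15 mM |  | 6.0 h |

alpha run (percent of the left-handed substrate and right-handed substrate together charged)

| time / min | left-handed product / % | right-handed product / % |
|---|---|---|
| 5.00 | 0 | 0 |
| 8.00 | 2 | 0 |
| 15.0 | 3 | 0 |
| 25.0 | 5 | 0 |
| 40.0 | 3 | 0 |
| 60.0 | 8 | 6 |

zeta run (percent of the left-handed substrate and right-handed substrate together charged)

| time / h | left-handed product / % | right-handed product / % |
|---|---|---|
| 0.417 | 1 | 2 |
| 0.833 | 5 | 4 |
| 1.33 | 7 | 3 |
| 1.50 | 11 | 4 |
| 2.00 | 16 | 6 |
| 2.50 | 16 | 11 |

(each reading ± 2 percentage points)

- free catalyst is single-handed; left-handed substrate and right-handed substrate are mirror images of each other, charged as a racemate, each of them at the stated concentration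
- as a solid, counted per litre of solution: solid reagent
- the numbers in the tables scatter by 2 percentage points (one standard deviation)
- at the start none of the solid reagent is in solution
- an excess is below zero if the other one leads

- left-handed product and right-handed product together, in percent of the left-handed substrate and right-handed substrate charged together, at 6.0 h
- excess of left-handed product over right-handed product in the product at 6.0 h
- whether the exchange between left-handed substrate and right-handed substrate keeps pace with the reaction: how far the product's excess at 6.0 h gets from its value without exchange to its value with instant exchange (above 80% keeps pace, below 20% hardly takes part, else lags behind)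

The zeta run seemed to contradict itself: left-handed over right-handed product stood at 2.67 at 2.00 h and at 1.45 at 2.50 h. But that fall rests on a rise of 5 percentage points in right-handed product, where a reading scatters by 2 points, so I summed the readings. Over both runs the sums gave 2.14, and I took this reading as s, the selectivity factor, the ratio of the two rates at equal substrates.

Let R and S be the fractions of left-handed and right-handed substrate remaining. Without exchange, ln R = s ln S. So when S reaches 0.5, the yield is 63.6% and the product's excess 21.4%. With instant exchange the excess stays at (s−1)/(s+1), or 36.3%. The pace of the zeta run up to 2.50 h, carried over to the flask with its larger charge of solid reagent and held steady, gave 64.8% at 6.0 h, close to that yield. In the zeta run the readings up to 1.50 h gave a ratio of 1.85 and the later ones 1.88, about the same. This was a lean within the scatter, but I committed to an excess near 36.3% and an exchange that keeps pace.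

The forecast gave 60%, 33% and lags behind, saying "The late rise in right-handed product suggests exchange is not keeping up". The flask gave 59.5%, 34.9% and keeps pace.

    partner + free catalyst + left-handed substrate → free catalyst + left-handed product (k = 83.0 L² mol⁻² s⁻¹)
    partner + free catalyst + right-handed substrate → free catalyst + right-handed product (k = 40.0 L² mol⁻² s⁻¹)
    left-handed substrate + racemization catalyst ⇌ right-handed substrate + racemization catalyst, rate k3*[racemization catalyst]*[left-handed substrate] forward; the back reaction follows from the equilibrium constant (k = 28.0 L mol⁻¹ s⁻¹)
    2 partner → self-condensation product (k = 0.340 L mol⁻¹ s⁻¹)
    solid reagent ⇌ partner, rate k5*(cs5 - [partner]) while solid is left; crystals form when [partner] > cs5 (solubility = 6.80 mM, k = 1.90 × 10⁻⁴ s⁻¹)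
    free catalyst + impurity → spent catalyst (k = 660 L mol⁻¹ s⁻¹)

In the flask, the exchange half-life from these constants is 22.9 s, far shorter than the 2.9 h half-life of left-handed substrate by its product path at 6.00 h. The flask's product excess gets 99.7% of the way to its value with instant exchange. A neighbouring flask with 0.60 mM of impurity reaches a yield of 36.0%; my s gives 36.3% for it, and its excess is 34.9%.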